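## Analysis of the target

The target is a 19-membered ansa-macrolactam: an aminohydroquinone (ring C16–C21, nitrogen on C20, hydroxyls on C18 and C21) is bridged meta, from C20 through the amide carbonyl C1 and the chain C2–C15 back to C16. The chain holds seven stereocentres in three clusters: C6 (S, OMe) and C7 (S, carbamate) are syn; C10 (S, methyl), C11 (R, OMe) and C12 (S, OMe) are 10,11-syn and 11,12-anti; C14 (S, methyl) and the benzylic C15 (R, OMe) are syn. The clusters are insulated from one another by the C8=C9 alkene and the C13 methylene, so each must be set by a reagent and cannot be relayed from a neighbour. All three alkenes are Z: the (2Z,4Z)-dienamide and the trisubstituted C8=C9 bond, on which C7 and C10 are cis. Sensitive features are the hydroquinone (air oxidation to the quinone), the primary allylic carbamate on C7, the Z,Z-dienamide (drifts towards 2E with base, heat or nucleophiles) and the α-alkoxy aldehydes needed on the way. The hard part is the trisubstituted Z alkene between two stereocentres: ordinary olefinations of α-methyl carbonyl compounds favour the other isomer, and it must coexist with two further Z alkenes and a macrocyclization. The strategy rests on C7–C11: with the oxygen on C11 as ring oxygen and C7 as carbonyl, these five carbons are an α-methyl-α,β-unsaturated δ-lactone (a 5,6-dihydropyran-2-one), a six-membered ring in which C8=C9 can only hold C7 and C10 cis.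

## Retrosynthetic reasoning

**Hydroquinone.** 50 is taken back to quinone 49 and this to the dimethyl ether 48; the bonds cut are the two O–CH3 bonds on C18 and C21. The free hydroquinone would not survive the oxidants and bases of the route. Methyl ethers are preferred to silyl ethers because an aryl silyl ether ortho to a nitro group is cleaved by the alkoxide, hydroxide and fluoride conditions that recur, and because the nitro-dimethoxy arene is reached in one step from the catalogue phenol 1. The forward reactions must oxidize only the electron-rich arene and then reduce the quinone.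

**Carbamate.** 48 goes back to alcohol 46 and its silyl ether 45 (C7–O carbamoyl bond). The primary carbamate has acidic N–H bonds and an allylic C–O bond, so it is put on after the ring is closed.

**C2=C3 and the macrocycle.** 45 is opened at C2=C3 to the aldehyde–phosphonate 44. Cutting here and not at N–C1 means the amide is made intermolecularly, from aniline 37 and acid 42 (giving 43), where a sluggish aniline can be pushed with excess acid. The 2Z alkene, the one most easily lost, is then formed last under kinetic control and never has to survive carboxyl activation. The forward step must close a 19-membered ring and give Z; the diaryl phosphonate in 42 (from 38 and 39 by way of 40 and 41) is chosen for that.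

**Aniline and C4=C5.** 37 comes from nitro compound 36; the nitrogen is carried as nitro from the start because a free aniline would not tolerate the aldehydes, acyl chlorides and alkylating agents used. 36 goes back through ester 35 to aldehyde 33 and phosphonate 34 (C4=C5 cut). The forward olefination must be Z-selective and must not epimerize the α-methoxy centre C6.

**C6–C7.** 33 derives, through 32 and 31, from aldol adduct 30, which is cut between the two oxygenated carbons into Z-enal 26 and glycolate imide 29 (from 27 and 28). One reaction sets both centres, and the auxiliary supplies the control that the remote C10 cannot.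

**Opening the template.** 26 comes from Weinreb amide 25, this from hydroxy amide 24, and 24 from lactone 23 by cleavage of the acyl–oxygen bond between C7 and the C11 oxygen. This is where the lactone pays a second time: opening frees the C11 hydroxyl alone for methylation and leaves C7 as a carbonyl ready for the C6–C7 bond.

**C8=C9.** 23 is cut at C8=C9 to the methacrylate 22 by ring-closing metathesis, and 22 to alcohol 20 and acyl chloride 21. The alkene is formed inside a six-membered ring and has no geometric choice; the two carbons lost are terminal methylenes. This is the one step of the route without a close substrate analogue, and it is placed early.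

**C10–C11.** 20 is cut between C10 and C11 into α-methoxy aldehyde 17 and the crotyl unit of 18, delivered as the chiral (Z)-crotylborane 19. A closed transition state turns the Z geometry of 19 into the 10,11-syn pair, and the preference of the α-alkoxy aldehyde for the 11,12-anti product works with the reagent.

**C12 and the two-carbon link.** 17 comes from 16, 15 and the α-hydroxy imide 14 (C12–O bond, by oxygen transfer to the enolate of 13). 13 comes from enoyl imide 12 and this from aldehyde 7 and phosphonate 11 (C12–C13 bond; 11 from 8 and 9). C13 is a methylene, so no carbonyl addition can form C12–C13 or set C12. An olefination followed by saturation brings in C11 and C12 already bound to the auxiliary that then controls C12.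

**C14–C15.** 7 goes back through 6 and 5 to aldol adduct 4, cut at C14–C15 into aryl aldehyde 2 (from 1) and propionimide 3. The syn aldol sets both centres on a cheap, non-enolizable aldehyde and fixes the absolute configuration of the whole southern half.

## Alternatives that were turned down

Alternative 1: Here the arene would not be bought but assembled in the ring-closing step. The disconnection cuts three arene bonds, C18–C19, C20–C21 and C16–C21. C16–C18 come from an alkenyl(methoxy)carbene bound to a Cr(CO)5 fragment, C21 from one of its carbonyl ligands, and C19–C20 from a terminal ynamide at the other end of the finished ansa chain. In the forward Dötz benzannulation the alkyne inserts into the chromium–carbene bond, a carbonyl ligand inserts to give a dienylketene, and 6π-electrocyclization with tautomerization gives the N-(4-methoxybenzyl) macrolactam A1. A1 has the C21 phenol free and C18 as its methyl ether, and arene and 19-membered ring form together.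
- For it: the highest convergence of all options; an intrinsic regiochemistry (the substituted alkyne carbon ends next to the new phenol) that fits nitrogen on C20 beside C21–OH; and no nitro group, so hydrogenation and organometallic reagents stay available for the chain.
- Against it: the carbene would have to be generated at the end of a long, densely functionalized chain by organolithium and metal-carbonyl chemistry that the carbamate, the dienamide and the allylic ethers tolerate poorly. Ynamides can divert to cyclobutenones or double insertion. The annulation must also overcome the entropy of a 19-atom tether, where strain can override the normal regiochemistry, and heating a Z,Z-dienamide with a low-valent metal invites isomerization. A1 is also not the target: the N-benzyl group and the C18 methyl ether still have to be removed, again through the quinone.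
- Comparison: shorter on paper and stronger on convergence, but three independent uncertainties are stacked in one late step and C8=C9 is left unsolved. The chosen route spends more steps but confines its open question to a six-membered ring closure on an early intermediate.

Alternative 2: The ring would be cut at C4–C5, taken back to an alkyne. An open-chain diyne with methyl caps, one alkyne conjugated to the (2Z)-enamide and one propargylic to C6, would be closed by ring-closing alkyne metathesis to the macrocyclic 4,5-didehydro enyne lactam A2. The catalyst would be the molybdenum alkylidyne A3, the complex of formula Mo(≡CC6H4OMe)(OSiPh3)3, and a cis-selective semi-reduction would then give the 4Z alkene.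
- For it: the closure is driven by loss of a small volatile alkyne, forms large rings dependably and has no geometric issue of its own. The 4Z geometry follows stereospecifically from the reduction. The silyl-protected hydroquinone of A2 can be released by fluoride without any redox step. On these points it is as strong as or stronger than the chosen endgame, which depends on kinetic Z selection in a ring-forming olefination and needs an oxidation–reduction pair to free the hydroquinone.
- Against it: the semi-reduction has to pick one triple bond of a conjugated enyne in the presence of three alkenes, the kind of substrate on which Lindlar-type reductions stall or over-reduce. The anilide N–H and any protic impurity deactivate the silanolate-ligated alkylidyne A3 at the most valuable stage. The propargylic C6 centre is exposed, and silyl ethers of an ortho-substituted aminophenol would have to last the whole sequence.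
- Comparison: decisive is that this disconnection does nothing for the trisubstituted Z alkene C8=C9 or for C2=C3, which would still need separate Z-selective olefinations. The chosen strategy gives up the elegant closure but locks C8=C9 by ring constraint where failure is cheap, with a commercial, air-stable catalyst.

Alternative 3: The cut is the N–C20 bond. An open-chain primary (2Z,4Z)-dienamide carrying an iodide on C20 would be cyclized by a Goldberg-type amidation to macrolactam A4, which has allyl-protected phenols and a silyl ether on C7. The catalyst would be copper monoiodide A5, used with a 1,2-diamine ligand and a carbonate base in a hot solvent.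
- For it: aryl iodide and primary amide are robust handles that pass through almost any chain-building chemistry. No nitro group restricts the reductants, so the C12–C13 saturation that costs a diimide step in the chosen route would be a plain hydrogenation. Copper-mediated amidation is an established way to close macrolactams of this size. On functional-group latitude and on the reliability of the bond-forming event this alternative is the stronger one.
- Against it: the closure with A5 needs about 100 °C and base for hours, conditions under which a 2Z,4Z-dienamide with an N–H is likely to drift towards 2E by reversible conjugate addition or thermal isomerization. The iodide lies ortho to an allyloxy group. The endgame is awkward, because removing the allyl ethers of A4 with zerovalent palladium competes with ionization of the allylic carbamate on C7, so the carbamate would have to be introduced in the presence of free phenols. It also gives no answer to C8=C9.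
- Comparison: the chosen route closes the macrocycle at or below room temperature and keeps an orthogonal endgame, and pays for this with nitro-compatible reagents throughout.

Key step: step 15

Remark: 1 is taken as a catalogue compound; 41–44 are used as both epimers at the phosphorus-bearing carbon, a centre that disappears in step 32; locants C1–C21 in the names of 43–50 follow the numbering of the analysis.

## Route

Step 1
Reactants: 1 2-hydroxy-5-methoxy-3-nitrobenzaldehyde
Product: 2 2,5-dimethoxy-3-nitrobenzaldehyde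
Conditions: MeI, K2CO3, DMF, 50 °C
Reagents that add atoms: iodomethane, CI
Why: Williamson O-methylation; the ortho-nitrophenol is acidic enough for carbonate, the phenoxide is the only nucleophile, and the aldehyde cannot enolize.

Step 2
Reactants: 2 2,5-dimethoxy-3-nitrobenzaldehyde; 3 (R)-4-benzyl-3-propionyloxazolidin-2-one
Product: 4 (R)-4-benzyl-3-[(2R,3R)-3-(2,5-dimethoxy-3-nitrophenyl)-3-hydroxy-2-methylpropanoyl]oxazolidin-2-one
Conditions: 3, Bu2BOTf, Et3N, CH2Cl2, 0 °C; then 2, −78 → 0 °C; pH 7 buffer, MeOH, H2O2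
Reagents that add atoms: none
Why: Evans syn aldol: the Z-boron enolate reacts through a closed chair transition state with the imide dipoles opposed, the aldehyde approaching the enolate face away from the benzyl group; the (R)-auxiliary therefore should give the (2R,3R) adduct, which is the syn C14/C15 pair of the target. The electron-poor aryl aldehyde is a good acceptor and cannot enolize.

Step 3
Reactants: 4 (R)-4-benzyl-3-[(2R,3R)-3-(2,5-dimethoxy-3-nitrophenyl)-3-hydroxy-2-methylpropanoyl]oxazolidin-2-one
Product: 5 (R)-4-benzyl-3-[(2R,3R)-3-(2,5-dimethoxy-3-nitrophenyl)-3-methoxy-2-methylpropanoyl]oxazolidin-2-one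
Conditions: Me3OBF4, 1,8-bis(dimethylamino)naphthalene, 4 Å MS, CH2Cl2, rt
Reagents that add atoms: trimethyloxonium tetrafluoroborate, C[O+](C)C.F[B-](F)(F)F
Why: O-methylation with Meerwein's salt and a non-nucleophilic proton scavenger; the hydroxyl is alkylated without forming an alkoxide, so retro-aldol cleavage and epimerization at C14 are avoided.

Step 4
Reactants: 5 (R)-4-benzyl-3-[(2R,3R)-3-(2,5-dimethoxy-3-nitrophenyl)-3-methoxy-2-methylpropanoyl]oxazolidin-2-one
Product: 6 (2S,3R)-3-(2,5-dimethoxy-3-nitrophenyl)-3-methoxy-2-methylpropan-1-ol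
Conditions: LiBH4, MeOH (1 equiv), THF, 0 °C; aq. NaOH
Reagents that add atoms: none
Why: Reductive removal of the Evans auxiliary: borohydride attacks the exocyclic imide carbonyl and takes the acyl group to the primary alcohol; nitroarene and ethers are inert to LiBH4 and no stereocentre is touched.

Step 5
Reactants: 6 (2S,3R)-3-(2,5-dimethoxy-3-nitrophenyl)-3-methoxy-2-methylpropan-1-ol
Product: 7 (2R,3R)-3-(2,5-dimethoxy-3-nitrophenyl)-3-methoxy-2-methylpropanal
Conditions: Dess–Martin periodinane, NaHCO3, CH2Cl2, 0 °C → rt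
Reagents that add atoms: none
Why: Dess–Martin oxidation under buffered, non-basic conditions should give the α-branched aldehyde without epimerizing C14; it is used without storage.

Step 6
Reactants: 8 2-(diethoxyphosphoryl)acetic acid; 9 (S)-4-benzyloxazolidin-2-one
Product: 11 (S)-4-benzyl-3-[2-(diethoxyphosphoryl)acetyl]oxazolidin-2-one, via pivalic mixed anhydride 10 (not isolated)
Conditions: t-BuCOCl, Et3N, THF, −20 °C; then 9, LiCl, rt
Reagents that add atoms: none
Why: N-acylation of the oxazolidinone through a mixed pivalic anhydride with LiCl/Et3N activation; the hindered pivaloyl carbonyl is not attacked, so the phosphonoacetyl group is transferred.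

Step 7
Reactants: 7 (2R,3R)-3-(2,5-dimethoxy-3-nitrophenyl)-3-methoxy-2-methylpropanal; 11 (S)-4-benzyl-3-[2-(diethoxyphosphoryl)acetyl]oxazolidin-2-one
Product: 12 (S)-4-benzyl-3-[(2E,4S,5R)-5-(2,5-dimethoxy-3-nitrophenyl)-5-methoxy-4-methylpent-2-enoyl]oxazolidin-2-one
Conditions: LiCl, i-Pr2NEt, MeCN, rt
Reagents that add atoms: none
Why: Horner–Wadsworth–Emmons olefination under Masamune–Roush conditions; the lithium-chelated phosphonate is deprotonated by an amine base mild enough to leave C14 intact, and C11 and C12 arrive already bound to the auxiliary that will control C12. The alkene geometry is immaterial because the double bond is saturated next.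

Step 8
Reactants: 12 (S)-4-benzyl-3-[(2E,4S,5R)-5-(2,5-dimethoxy-3-nitrophenyl)-5-methoxy-4-methylpent-2-enoyl]oxazolidin-2-one
Product: 13 (S)-4-benzyl-3-[(4S,5R)-5-(2,5-dimethoxy-3-nitrophenyl)-5-methoxy-4-methylpentanoyl]oxazolidin-2-one
Conditions: 2-O2NC6H4SO2NHNH2 (excess, in portions), Et3N, CH2Cl2, rt
Reagents that add atoms: none
Why: Diimide reduction: HN=NH generated in the flask delivers two hydrogens to the C12=C13 bond through a concerted six-centre transition state and does not reduce nitro groups, which rules out catalytic hydrogenation here; C14 is not affected.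

Step 9
Reactants: 13 (S)-4-benzyl-3-[(4S,5R)-5-(2,5-dimethoxy-3-nitrophenyl)-5-methoxy-4-methylpentanoyl]oxazolidin-2-one
Product: 14 (S)-4-benzyl-3-[(2S,4S,5R)-5-(2,5-dimethoxy-3-nitrophenyl)-2-hydroxy-5-methoxy-4-methylpentanoyl]oxazolidin-2-one
Conditions: NaN(SiMe3)2, THF, −78 °C; 3-phenyl-2-(phenylsulfonyl)oxaziridine; camphorsulfonic acid quench
Reagents that add atoms: 3-phenyl-2-(phenylsulfonyl)oxaziridine, O=S(=O)(c1ccccc1)N1OC1c1ccccc1
Why: Enolate hydroxylation with a Davis oxaziridine: the chelated Z-sodium enolate of the imide is attacked by the electrophilic oxygen on the face opposite the benzyl group, which for the (S)-auxiliary should give the (2S) alcohol, the C12 configuration of the target; the acidic quench prevents acyl migration.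

Step 10
Reactants: 14 (S)-4-benzyl-3-[(2S,4S,5R)-5-(2,5-dimethoxy-3-nitrophenyl)-2-hydroxy-5-methoxy-4-methylpentanoyl]oxazolidin-2-one
Product: 15 (S)-4-benzyl-3-[(2S,4S,5R)-5-(2,5-dimethoxy-3-nitrophenyl)-2,5-dimethoxy-4-methylpentanoyl]oxazolidin-2-one
Conditions: Me3OBF4, 1,8-bis(dimethylamino)naphthalene, 4 Å MS, CH2Cl2, rt
Reagents that add atoms: trimethyloxonium tetrafluoroborate, C[O+](C)C.F[B-](F)(F)F
Why: Neutral O-methylation as in step 3; without an alkoxide, epimerization at C12 and attack of the C12 oxygen on the oxazolidinone carbonyl are avoided.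

Step 11
Reactants: 15 (S)-4-benzyl-3-[(2S,4S,5R)-5-(2,5-dimethoxy-3-nitrophenyl)-2,5-dimethoxy-4-methylpentanoyl]oxazolidin-2-one
Product: 16 (2S,4S,5R)-5-(2,5-dimethoxy-3-nitrophenyl)-2,5-dimethoxy-4-methylpentan-1-ol
Conditions: LiBH4, MeOH (1 equiv), THF, 0 °C; aq. NaOH
Reagents that add atoms: none
Why: Reductive cleavage of the imide as in step 4; the α-methoxy group does not interfere and the auxiliary is released.

Step 12
Reactants: 16 (2S,4S,5R)-5-(2,5-dimethoxy-3-nitrophenyl)-2,5-dimethoxy-4-methylpentan-1-ol
Product: 17 (2S,4S,5R)-5-(2,5-dimethoxy-3-nitrophenyl)-2,5-dimethoxy-4-methylpentanal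
Conditions: Dess–Martin periodinane, NaHCO3, CH2Cl2, 0 °C
Reagents that add atoms: none
Why: Dess–Martin oxidation; the α-methoxy aldehyde is configurationally fragile, so it is made under buffered conditions and used at once at −78 °C.

Step 13
Reactants: 17 (2S,4S,5R)-5-(2,5-dimethoxy-3-nitrophenyl)-2,5-dimethoxy-4-methylpentanal; 18 cis-2-butene
Product: 20 (3S,4R,5S,7S,8R)-8-(2,5-dimethoxy-3-nitrophenyl)-5,8-dimethoxy-3,7-dimethyloct-1-en-4-ol, via Z-crotyldiisopinocampheylborane 19 (not isolated)
Conditions: 18, KOt-Bu, n-BuLi, THF, −78 → −45 °C; (+)-Ipc2BOMe (from (−)-α-pinene), −78 °C; BF3·OEt2; 17, −78 °C; NaOH, H2O2, 0 °C → rt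
Reagents that add atoms: none
Why: Brown crotylboration: the (Z)-crotylborane adds through a chair transition state, so its Z geometry becomes the 10,11-syn relationship, and the isopinocampheyl groups derived from (−)-α-pinene select the aldehyde face that gives 11R. The inherent preference of an α-alkoxy aldehyde with (Z)-crotylboron reagents (Cornforth-type, 11,12-anti) points the same way, so reagent and substrate control are matched.

Step 14
Reactants: 20 (3S,4R,5S,7S,8R)-8-(2,5-dimethoxy-3-nitrophenyl)-5,8-dimethoxy-3,7-dimethyloct-1-en-4-ol; 21 methacryloyl chloride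
Product: 22 (3S,4R,5S,7S,8R)-8-(2,5-dimethoxy-3-nitrophenyl)-5,8-dimethoxy-3,7-dimethyloct-1-en-4-yl 2-methylprop-2-enoate
Conditions: 21, Et3N, DMAP (cat.), CH2Cl2, 0 °C → rt
Reagents that add atoms: none
Why: Esterification of the hindered secondary alcohol with an acyl chloride under DMAP catalysis; no stereocentre is involved and the alkenes are untouched.

Step 15
Reactants: 22 (3S,4R,5S,7S,8R)-8-(2,5-dimethoxy-3-nitrophenyl)-5,8-dimethoxy-3,7-dimethyloct-1-en-4-yl 2-methylprop-2-enoate
Product: 23 (5S,6R)-6-[(1S,3S,4R)-4-(2,5-dimethoxy-3-nitrophenyl)-1,4-dimethoxy-3-methylbutyl]-3,5-dimethyl-5,6-dihydro-2H-pyran-2-one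
Conditions: RuCl2(PCy3)(H2IMes)(=CHPh) (second-generation Grubbs catalyst, 10 mol %), toluene (0.005 M), 80 °C, argon sparge
Reagents that add atoms: none
Why: Ring-closing olefin metathesis of the kind established for acrylate and methacrylate esters of homoallylic alcohols. The ruthenium benzylidene should initiate at the monosubstituted C9 vinyl group, because the electron-poor 1,1-disubstituted methacrylate alkene neither initiates nor homodimerizes readily; the C9 alkylidene then adds across the methacrylate C=C in a [2+2] step, and cycloreversion of the ruthenacyclobutane forms the C8=C9 bond and releases the two terminal methylenes as ethylene, whose escape drives the reaction. The ring closed is the six-membered 5,6-dihydropyran-2-one (ring oxygen, C7, C8, C9, C10, C11) with both alkene carbons inside it, so C7 and C10 can only be cis, which is the Z geometry of the target. No stereocentre is formed, and C10 and C11 are spectators under these neutral conditions. The selectivities needed are ring closure over intermolecular cross-metathesis at the vinyl end, secured by dilution and the favourable ring size, and absence of ruthenium hydride double-bond migration towards C10, limited by short reaction time and exclusion of air. Heating is needed because the ester prefers the s-trans conformation, which holds the two alkenes apart. The nitro group and the methyl ethers are inert to the catalyst.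

Step 16
Reactants: 23 (5S,6R)-6-[(1S,3S,4R)-4-(2,5-dimethoxy-3-nitrophenyl)-1,4-dimethoxy-3-methylbutyl]-3,5-dimethyl-5,6-dihydro-2H-pyran-2-one
Product: 24 (2Z,4S,5R,6S,8S,9R)-9-(2,5-dimethoxy-3-nitrophenyl)-5-hydroxy-N,6,9-trimethoxy-N,2,4,8-tetramethylnon-2-enamide
Conditions: MeNH(OMe)·HCl, AlMe3, CH2Cl2, 0 °C → rt; aq. KNaC4H4O6
Reagents that add atoms: N,O-dimethylhydroxylamine hydrochloride, CNOC.Cl
Why: Weinreb aminolysis of a lactone: the dimethylaluminium amide adds to the C7 carbonyl and the ring opens to an aluminium alkoxide, which cannot re-close before work-up; the alkene is not touched, so the cis relationship of C7 and C10 fixed by the ring is carried into the chain as the Z-enamide. The α-methyl group and the branched γ-carbon disfavour conjugate addition.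

Step 17
Reactants: 24 (2Z,4S,5R,6S,8S,9R)-9-(2,5-dimethoxy-3-nitrophenyl)-5-hydroxy-N,6,9-trimethoxy-N,2,4,8-tetramethylnon-2-enamide
Product: 25 (2Z,4S,5R,6S,8S,9R)-9-(2,5-dimethoxy-3-nitrophenyl)-N,5,6,9-tetramethoxy-N,2,4,8-tetramethylnon-2-enamide
Conditions: Me3OBF4, 1,8-bis(dimethylamino)naphthalene, 4 Å MS, CH2Cl2, 0 °C → rt (crude 24, used at once)
Reagents that add atoms: trimethyloxonium tetrafluoroborate, C[O+](C)C.F[B-](F)(F)F
Why: O-methylation with Meerwein's salt as in step 3, done immediately so that the C11 hydroxyl cannot close back onto C7; the weakly basic Weinreb amide oxygen is a poorer nucleophile than the alcohol.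

Step 18
Reactants: 25 (2Z,4S,5R,6S,8S,9R)-9-(2,5-dimethoxy-3-nitrophenyl)-N,5,6,9-tetramethoxy-N,2,4,8-tetramethylnon-2-enamide
Product: 26 (2Z,4S,5R,6S,8S,9R)-9-(2,5-dimethoxy-3-nitrophenyl)-5,6,9-trimethoxy-2,4,8-trimethylnon-2-enal
Conditions: i-Bu2AlH, THF, −78 °C; aq. KNaC4H4O6
Reagents that add atoms: none
Why: Weinreb amide reduction: the chelated tetrahedral aluminium adduct is stable at −78 °C and releases the aldehyde only on work-up, so over-reduction is avoided; at this temperature the nitro group is spared, and a neutral tartrate work-up keeps the Z geometry.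

Step 19
Reactants: 27 (R)-4-benzyloxazolidin-2-one; 28 methoxyacetyl chloride
Product: 29 (R)-4-benzyl-3-(2-methoxyacetyl)oxazolidin-2-one
Conditions: n-BuLi, THF, −78 °C; then 28, −78 → 0 °C
Reagents that add atoms: none
Why: N-acylation of the lithiated oxazolidinone with an acyl chloride, the standard preparation of a glycolate imide.

Step 20
Reactants: 26 (2Z,4S,5R,6S,8S,9R)-9-(2,5-dimethoxy-3-nitrophenyl)-5,6,9-trimethoxy-2,4,8-trimethylnon-2-enal; 29 (R)-4-benzyl-3-(2-methoxyacetyl)oxazolidin-2-one
Product: 30 (R)-4-benzyl-3-[(2R,3S,4Z,6S,7R,8S,10S,11R)-11-(2,5-dimethoxy-3-nitrophenyl)-3-hydroxy-2,7,8,11-tetramethoxy-4,6,10-trimethylundec-4-enoyl]oxazolidin-2-one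
Conditions: 29 (1.3 equiv), Bu2BOTf (1.2 equiv), Et3N, CH2Cl2, −78 → 0 °C; then 26, −78 → −20 °C; pH 7 buffer, MeOH, H2O2
Reagents that add atoms: none
Why: Evans syn glycolate aldol: the Z-boron enolate of the methoxyacetyl imide adds 1,2 to the enal through a chair transition state, the (R)-auxiliary directing the facial sense exactly as in step 2, which should give C6 and C7 syn with the target configuration. Reagent control is needed because the nearest stereocentre, C10, is remote; enolization is completed first so that the Z-enal never meets free Bu2BOTf.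

Step 21
Reactants: 30 (R)-4-benzyl-3-[(2R,3S,4Z,6S,7R,8S,10S,11R)-11-(2,5-dimethoxy-3-nitrophenyl)-3-hydroxy-2,7,8,11-tetramethoxy-4,6,10-trimethylundec-4-enoyl]oxazolidin-2-one
Product: 31 (R)-4-benzyl-3-[(2R,3S,4Z,6S,7R,8S,10S,11R)-3-(tert-butyldimethylsilyloxy)-11-(2,5-dimethoxy-3-nitrophenyl)-2,7,8,11-tetramethoxy-4,6,10-trimethylundec-4-enoyl]oxazolidin-2-one
Conditions: t-BuMe2SiOTf, 2,6-lutidine, CH2Cl2, −78 → 0 °C
Reagents that add atoms: tert-butyldimethylsilyl trifluoromethanesulfonate, CC(C)(C)[Si](C)(C)OS(=O)(=O)C(F)(F)F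
Why: Silylation of the hindered allylic alcohol with a silyl triflate and a hindered pyridine base; the silyl ether protects the C7 oxygen through the reductions, the olefinations and the ring closure.

Step 22
Reactants: 31 (R)-4-benzyl-3-[(2R,3S,4Z,6S,7R,8S,10S,11R)-3-(tert-butyldimethylsilyloxy)-11-(2,5-dimethoxy-3-nitrophenyl)-2,7,8,11-tetramethoxy-4,6,10-trimethylundec-4-enoyl]oxazolidin-2-one
Product: 32 (2S,3S,4Z,6S,7R,8S,10S,11R)-3-(tert-butyldimethylsilyloxy)-11-(2,5-dimethoxy-3-nitrophenyl)-2,7,8,11-tetramethoxy-4,6,10-trimethylundec-4-en-1-ol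
Conditions: LiBH4, MeOH (1 equiv), THF, 0 °C; aq. NaOH
Reagents that add atoms: none
Why: Reductive removal of the auxiliary as in step 4; the β-silyloxy and α-methoxy groups are stable to LiBH4.

Step 23
Reactants: 32 (2S,3S,4Z,6S,7R,8S,10S,11R)-3-(tert-butyldimethylsilyloxy)-11-(2,5-dimethoxy-3-nitrophenyl)-2,7,8,11-tetramethoxy-4,6,10-trimethylundec-4-en-1-ol
Product: 33 (2R,3S,4Z,6S,7R,8S,10S,11R)-3-(tert-butyldimethylsilyloxy)-11-(2,5-dimethoxy-3-nitrophenyl)-2,7,8,11-tetramethoxy-4,6,10-trimethylundec-4-enal
Conditions: Dess–Martin periodinane, NaHCO3, CH2Cl2, 0 °C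
Reagents that add atoms: none
Why: Dess–Martin oxidation to the α-methoxy aldehyde under buffered conditions; the aldehyde is used directly to protect the C6 stereocentre.

Step 24
Reactants: 33 (2R,3S,4Z,6S,7R,8S,10S,11R)-3-(tert-butyldimethylsilyloxy)-11-(2,5-dimethoxy-3-nitrophenyl)-2,7,8,11-tetramethoxy-4,6,10-trimethylundec-4-enal; 34 methyl 2-[bis(2,2,2-trifluoroethoxy)phosphoryl]acetate
Product: 35 methyl (2Z,4S,5S,6Z,8S,9R,10S,12S,13R)-5-(tert-butyldimethylsilyloxy)-13-(2,5-dimethoxy-3-nitrophenyl)-4,9,10,13-tetramethoxy-6,8,12-trimethyltrideca-2,6-dienoate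
Conditions: 34, KN(SiMe3)2, 18-crown-6, THF, −78 °C; then 33
Reagents that add atoms: none
Why: Still–Gennari olefination: with the trifluoroethyl phosphonate and a dissociated potassium counter-ion, elimination from the first-formed adduct is faster than its equilibration, so the Z-enoate forms under kinetic control; −78 °C and a pre-formed, non-nucleophilic anion preserve C6.

Step 25
Reactants: 35 methyl (2Z,4S,5S,6Z,8S,9R,10S,12S,13R)-5-(tert-butyldimethylsilyloxy)-13-(2,5-dimethoxy-3-nitrophenyl)-4,9,10,13-tetramethoxy-6,8,12-trimethyltrideca-2,6-dienoate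
Product: 36 (2Z,4S,5S,6Z,8S,9R,10S,12S,13R)-5-(tert-butyldimethylsilyloxy)-13-(2,5-dimethoxy-3-nitrophenyl)-4,9,10,13-tetramethoxy-6,8,12-trimethyltrideca-2,6-dien-1-ol
Conditions: i-Bu2AlH, CH2Cl2, −78 °C; aq. KNaC4H4O6
Reagents that add atoms: none
Why: 1,2-Reduction of the enoate to the allylic alcohol with i-Bu2AlH; the alkene geometry is retained and the nitro group tolerates the reagent at −78 °C.

Step 26
Reactants: 36 (2Z,4S,5S,6Z,8S,9R,10S,12S,13R)-5-(tert-butyldimethylsilyloxy)-13-(2,5-dimethoxy-3-nitrophenyl)-4,9,10,13-tetramethoxy-6,8,12-trimethyltrideca-2,6-dien-1-ol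
Product: 37 (2Z,4S,5S,6Z,8S,9R,10S,12S,13R)-13-(3-amino-2,5-dimethoxyphenyl)-5-(tert-butyldimethylsilyloxy)-4,9,10,13-tetramethoxy-6,8,12-trimethyltrideca-2,6-dien-1-ol
Conditions: Fe powder, NH4Cl, EtOH/H2O, 70 °C
Reagents that add atoms: none
Why: Dissolving-metal (Béchamp-type) reduction of the nitro group under near-neutral conditions; alkenes, silyl ether and allylic alcohol are not reduced, which is why the amine could be carried as nitro until now.

Step 27
Reactants: 38 diphenyl phosphite; 39 tert-butyl bromoacetate
Product: 40 tert-butyl 2-(diphenoxyphosphoryl)acetate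
Conditions: Et3N, CH2Cl2, 0 °C → rt
Reagents that add atoms: none
Why: Michaelis–Becker-type P-alkylation: the phosphite anion formed with Et3N displaces bromide from the activated primary α-bromo ester.

Step 28
Reactants: 40 tert-butyl 2-(diphenoxyphosphoryl)acetate
Product: 41 tert-butyl 2-(diphenoxyphosphoryl)propanoate
Conditions: NaH (1.0 equiv), MeI (1.0 equiv), THF, 0 °C → rt
Reagents that add atoms: iodomethane, CI
Why: C-methylation of the stabilized phosphonoacetate carbanion; one equivalent each of base and MeI limits double alkylation.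

Step 29
Reactants: 41 tert-butyl 2-(diphenoxyphosphoryl)propanoate
Product: 42 2-(diphenoxyphosphoryl)propanoic acid
Conditions: CF3CO2H, CH2Cl2, 0 °C → rt
Reagents that add atoms: none
Why: Acidolysis of the tert-butyl ester with loss of isobutene frees the carboxylic acid without exposing the aryl phosphonate esters to hydroxide, which would displace phenoxide at phosphorus.

Step 30
Reactants: 37 (2Z,4S,5S,6Z,8S,9R,10S,12S,13R)-13-(3-amino-2,5-dimethoxyphenyl)-5-(tert-butyldimethylsilyloxy)-4,9,10,13-tetramethoxy-6,8,12-trimethyltrideca-2,6-dien-1-ol; 42 2-(diphenoxyphosphoryl)propanoic acid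
Product: 43 2-(diphenoxyphosphoryl)propanamide of aniline 37 (C3 alcohol free)
Conditions: 42, EDC·HCl, CH2Cl2, 0 °C → rt
Reagents that add atoms: none
Why: Carbodiimide-mediated amide formation; without an acyl-transfer catalyst the aniline nitrogen is acylated in preference to the primary allylic alcohol. The stereocentre next to phosphorus is present as both epimers and is lost in step 32.

Step 31
Reactants: 43 2-(diphenoxyphosphoryl)propanamide of aniline 37 (C3 alcohol free)
Product: 44 C3 (Z)-enal of phosphonoamide 43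
Conditions: MnO2 (activated), CH2Cl2, rt
Reagents that add atoms: none
Why: MnO2 oxidation, selective for the allylic alcohol and neutral, should give the Z-enal without touching the anilide, the phosphonate or the alkene geometry.

Step 32
Reactants: 44 C3 (Z)-enal of phosphonoamide 43
Product: 45 (2Z,4Z,8Z)-7-O-(tert-butyldimethylsilyl)-18,21-di-O-methyl macrolactam
Conditions: NaI, DBU, THF, 0 °C → rt, slow addition of 44 (final 0.001 M)
Reagents that add atoms: none
Why: Intramolecular Horner–Wadsworth–Emmons olefination of the Ando type: the diaryl phosphonate speeds up collapse of the first-formed syn adduct, so the trisubstituted C2=C3 alkene should form Z under kinetic control while the 19-membered lactam closes. The sodium-chelated phosphonoamide is deprotonated by DBU, a base too weak to isomerize the Z-enal, and high dilution suppresses oligomers.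

Step 33
Reactants: 45 (2Z,4Z,8Z)-7-O-(tert-butyldimethylsilyl)-18,21-di-O-methyl macrolactam
Product: 46 (2Z,4Z,8Z)-7-hydroxy-18,21-di-O-methyl macrolactam
Conditions: HF·pyridine, pyridine, THF, 0 °C → rt
Reagents that add atoms: none
Why: Fluoride cleavage of the secondary silyl ether; buffered HF·pyridine is non-basic and leaves the dienamide geometry and the methyl ethers untouched.

Step 34
Reactants: 46 (2Z,4Z,8Z)-7-hydroxy-18,21-di-O-methyl macrolactam
Product: 48 (2Z,4Z,8Z)-7-O-carbamoyl-18,21-di-O-methyl macrolactam, via N-trichloroacetyl carbamate 47 (not isolated)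
Conditions: Cl3CC(O)NCO, CH2Cl2, 0 °C; then K2CO3, MeOH, 0 °C → rt
Reagents that add atoms: trichloroacetyl isocyanate, O=C=NC(=O)C(Cl)(Cl)Cl
Why: Carbamoylation with an acyl isocyanate: the C7 hydroxyl adds to the isocyanate and mild methanolysis removes the trichloroacetyl group; the anilide N–H is not nucleophilic enough to compete at 0 °C.

Step 35
Reactants: 48 (2Z,4Z,8Z)-7-O-carbamoyl-18,21-di-O-methyl macrolactam
Product: 49 (2Z,4Z,8Z)-7-O-carbamoyl macrolactam 18,21-quinone
Conditions: (NH4)2Ce(NO3)6, MeCN/H2O, 0 °C
Reagents that add atoms: water, O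
Why: Oxidative demethylation of a para-dimethoxyarene by tetravalent cerium: two one-electron oxidations with ipso attack of water release both methyl groups as methanol and give the para-quinone; the amido-dimethoxyarene is by far the most electron-rich part of the molecule, and only the para-quinone can form.

Step 36
Reactants: 49 (2Z,4Z,8Z)-7-O-carbamoyl macrolactam 18,21-quinone
Product: 50 CNP0109452.1
Conditions: Na2S2O4, EtOAc/H2O, rt, argon
Reagents that add atoms: none
Why: Two-electron reduction of the quinone by dithionite to the hydroquinone; alkenes, carbamate and amide are inert, and the product is isolated with exclusion of air.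

## Compound list

1 | 2-hydroxy-5-methoxy-3-nitrobenzaldehyde | O=Cc1cc(OC)cc([N+](=O)[O-])c1O | starting material
2 | 2,5-dimethoxy-3-nitrobenzaldehyde | O=Cc1cc(OC)cc([N+](=O)[O-])c1OC | intermediate
3 | (R)-4-benzyl-3-propionyloxazolidin-2-one | CCC(=O)N1[C@H](Cc2ccccc2)COC1=O | starting material
4 | (R)-4-benzyl-3-[(2R,3R)-3-(2,5-dimethoxy-3-nitrophenyl)-3-hydroxy-2-methylpropanoyl]oxazolidin-2-one | O=C1OC[C@@H](Cc2ccccc2)N1C(=O)[C@H](C)[C@@H](O)c1cc(OC)cc([N+](=O)[O-])c1OC | intermediate
5 | (R)-4-benzyl-3-[(2R,3R)-3-(2,5-dimethoxy-3-nitrophenyl)-3-methoxy-2-methylpropanoyl]oxazolidin-2-one | O=C1OC[C@@H](Cc2ccccc2)N1C(=O)[C@H](C)[C@@H](OC)c1cc(OC)cc([N+](=O)[O-])c1OC | intermediate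
6 | (2S,3R)-3-(2,5-dimethoxy-3-nitrophenyl)-3-methoxy-2-methylpropan-1-ol | OC[C@H](C)[C@@H](OC)c1cc(OC)cc([N+](=O)[O-])c1OC | intermediate
7 | (2R,3R)-3-(2,5-dimethoxy-3-nitrophenyl)-3-methoxy-2-methylpropanal | O=C[C@H](C)[C@@H](OC)c1cc(OC)cc([N+](=O)[O-])c1OC | intermediate
8 | 2-(diethoxyphosphoryl)acetic acid | CCOP(=O)(OCC)CC(=O)O | starting material
9 | (S)-4-benzyloxazolidin-2-one | O=C1N[C@@H](Cc2ccccc2)CO1 | starting material
10 | 2-(diethoxyphosphoryl)acetic pivalic anhydride (formed in the flask) | CCOP(=O)(OCC)CC(=O)OC(=O)C(C)(C)C | intermediate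
11 | (S)-4-benzyl-3-[2-(diethoxyphosphoryl)acetyl]oxazolidin-2-one | CCOP(=O)(OCC)CC(=O)N1[C@@H](Cc2ccccc2)COC1=O | intermediate
12 | (S)-4-benzyl-3-[(2E,4S,5R)-5-(2,5-dimethoxy-3-nitrophenyl)-5-methoxy-4-methylpent-2-enoyl]oxazolidin-2-one | O=C1OC[C@H](Cc2ccccc2)N1C(=O)/C=C/[C@H](C)[C@@H](OC)c1cc(OC)cc([N+](=O)[O-])c1OC | intermediate
13 | (S)-4-benzyl-3-[(4S,5R)-5-(2,5-dimethoxy-3-nitrophenyl)-5-methoxy-4-methylpentanoyl]oxazolidin-2-one | O=C1OC[C@H](Cc2ccccc2)N1C(=O)CC[C@H](C)[C@@H](OC)c1cc(OC)cc([N+](=O)[O-])c1OC | intermediate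
14 | (S)-4-benzyl-3-[(2S,4S,5R)-5-(2,5-dimethoxy-3-nitrophenyl)-2-hydroxy-5-methoxy-4-methylpentanoyl]oxazolidin-2-one | O=C1OC[C@H](Cc2ccccc2)N1C(=O)[C@@H](O)C[C@H](C)[C@@H](OC)c1cc(OC)cc([N+](=O)[O-])c1OC | intermediate
15 | (S)-4-benzyl-3-[(2S,4S,5R)-5-(2,5-dimethoxy-3-nitrophenyl)-2,5-dimethoxy-4-methylpentanoyl]oxazolidin-2-one | O=C1OC[C@H](Cc2ccccc2)N1C(=O)[C@@H](OC)C[C@H](C)[C@@H](OC)c1cc(OC)cc([N+](=O)[O-])c1OC | intermediate
16 | (2S,4S,5R)-5-(2,5-dimethoxy-3-nitrophenyl)-2,5-dimethoxy-4-methylpentan-1-ol | OC[C@@H](OC)C[C@H](C)[C@@H](OC)c1cc(OC)cc([N+](=O)[O-])c1OC | intermediate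
17 | (2S,4S,5R)-5-(2,5-dimethoxy-3-nitrophenyl)-2,5-dimethoxy-4-methylpentanal | O=C[C@@H](OC)C[C@H](C)[C@@H](OC)c1cc(OC)cc([N+](=O)[O-])c1OC | intermediate
18 | cis-2-butene | C/C=C\C | starting material
19 | (Z)-but-2-enyl-diisopinocampheylborane, isopinocampheyl groups from (−)-α-pinene (formed in the flask) | C/C=C\CB([C@H]1C[C@H]2C[C@@H]([C@@H]1C)C2(C)C)[C@H]1C[C@H]2C[C@@H]([C@@H]1C)C2(C)C | intermediate
20 | (3S,4R,5S,7S,8R)-8-(2,5-dimethoxy-3-nitrophenyl)-5,8-dimethoxy-3,7-dimethyloct-1-en-4-ol | C=C[C@H](C)[C@@H](O)[C@@H](OC)C[C@H](C)[C@@H](OC)c1cc(OC)cc([N+](=O)[O-])c1OC | intermediate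
21 | methacryloyl chloride | C=C(C)C(=O)Cl | starting material
22 | (3S,4R,5S,7S,8R)-8-(2,5-dimethoxy-3-nitrophenyl)-5,8-dimethoxy-3,7-dimethyloct-1-en-4-yl 2-methylprop-2-enoate | C=C(C)C(=O)O[C@H]([C@@H](C)C=C)[C@@H](OC)C[C@H](C)[C@@H](OC)c1cc(OC)cc([N+](=O)[O-])c1OC | intermediate
23 | (5S,6R)-6-[(1S,3S,4R)-4-(2,5-dimethoxy-3-nitrophenyl)-1,4-dimethoxy-3-methylbutyl]-3,5-dimethyl-5,6-dihydro-2H-pyran-2-one | O=C1O[C@H]([C@@H](C)C=C1C)[C@@H](OC)C[C@H](C)[C@@H](OC)c2cc(OC)cc([N+](=O)[O-])c2OC | intermediate
24 | (2Z,4S,5R,6S,8S,9R)-9-(2,5-dimethoxy-3-nitrophenyl)-5-hydroxy-N,6,9-trimethoxy-N,2,4,8-tetramethylnon-2-enamide | CON(C)C(=O)/C(C)=C\[C@H](C)[C@@H](O)[C@@H](OC)C[C@H](C)[C@@H](OC)c1cc(OC)cc([N+](=O)[O-])c1OC | intermediate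
25 | (2Z,4S,5R,6S,8S,9R)-9-(2,5-dimethoxy-3-nitrophenyl)-N,5,6,9-tetramethoxy-N,2,4,8-tetramethylnon-2-enamide | CON(C)C(=O)/C(C)=C\[C@H](C)[C@@H](OC)[C@@H](OC)C[C@H](C)[C@@H](OC)c1cc(OC)cc([N+](=O)[O-])c1OC | intermediate
26 | (2Z,4S,5R,6S,8S,9R)-9-(2,5-dimethoxy-3-nitrophenyl)-5,6,9-trimethoxy-2,4,8-trimethylnon-2-enal | O=C/C(C)=C\[C@H](C)[C@@H](OC)[C@@H](OC)C[C@H](C)[C@@H](OC)c1cc(OC)cc([N+](=O)[O-])c1OC | intermediate
27 | (R)-4-benzyloxazolidin-2-one | O=C1N[C@H](Cc2ccccc2)CO1 | starting material
28 | methoxyacetyl chloride | COCC(=O)Cl | starting material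
29 | (R)-4-benzyl-3-(2-methoxyacetyl)oxazolidin-2-one | COCC(=O)N1[C@H](Cc2ccccc2)COC1=O | intermediate
30 | (R)-4-benzyl-3-[(2R,3S,4Z,6S,7R,8S,10S,11R)-11-(2,5-dimethoxy-3-nitrophenyl)-3-hydroxy-2,7,8,11-tetramethoxy-4,6,10-trimethylundec-4-enoyl]oxazolidin-2-one | O=C1OC[C@@H](Cc2ccccc2)N1C(=O)[C@H](OC)[C@@H](O)/C(C)=C\[C@H](C)[C@@H](OC)[C@@H](OC)C[C@H](C)[C@@H](OC)c1cc(OC)cc([N+](=O)[O-])c1OC | intermediate
31 | (R)-4-benzyl-3-[(2R,3S,4Z,6S,7R,8S,10S,11R)-3-(tert-butyldimethylsilyloxy)-11-(2,5-dimethoxy-3-nitrophenyl)-2,7,8,11-tetramethoxy-4,6,10-trimethylundec-4-enoyl]oxazolidin-2-one | O=C1OC[C@@H](Cc2ccccc2)N1C(=O)[C@H](OC)[C@@H](O[Si](C)(C)C(C)(C)C)/C(C)=C\[C@H](C)[C@@H](OC)[C@@H](OC)C[C@H](C)[C@@H](OC)c1cc(OC)cc([N+](=O)[O-])c1OC | intermediate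
32 | (2S,3S,4Z,6S,7R,8S,10S,11R)-3-(tert-butyldimethylsilyloxy)-11-(2,5-dimethoxy-3-nitrophenyl)-2,7,8,11-tetramethoxy-4,6,10-trimethylundec-4-en-1-ol | OC[C@H](OC)[C@@H](O[Si](C)(C)C(C)(C)C)/C(C)=C\[C@H](C)[C@@H](OC)[C@@H](OC)C[C@H](C)[C@@H](OC)c1cc(OC)cc([N+](=O)[O-])c1OC | intermediate
33 | (2R,3S,4Z,6S,7R,8S,10S,11R)-3-(tert-butyldimethylsilyloxy)-11-(2,5-dimethoxy-3-nitrophenyl)-2,7,8,11-tetramethoxy-4,6,10-trimethylundec-4-enal | O=C[C@H](OC)[C@@H](O[Si](C)(C)C(C)(C)C)/C(C)=C\[C@H](C)[C@@H](OC)[C@@H](OC)C[C@H](C)[C@@H](OC)c1cc(OC)cc([N+](=O)[O-])c1OC | intermediate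
34 | methyl 2-[bis(2,2,2-trifluoroethoxy)phosphoryl]acetate | COC(=O)CP(=O)(OCC(F)(F)F)OCC(F)(F)F | starting material
35 | methyl (2Z,4S,5S,6Z,8S,9R,10S,12S,13R)-5-(tert-butyldimethylsilyloxy)-13-(2,5-dimethoxy-3-nitrophenyl)-4,9,10,13-tetramethoxy-6,8,12-trimethyltrideca-2,6-dienoate | COC(=O)/C=C\[C@H](OC)[C@@H](O[Si](C)(C)C(C)(C)C)/C(C)=C\[C@H](C)[C@@H](OC)[C@@H](OC)C[C@H](C)[C@@H](OC)c1cc(OC)cc([N+](=O)[O-])c1OC | intermediate
36 | (2Z,4S,5S,6Z,8S,9R,10S,12S,13R)-5-(tert-butyldimethylsilyloxy)-13-(2,5-dimethoxy-3-nitrophenyl)-4,9,10,13-tetramethoxy-6,8,12-trimethyltrideca-2,6-dien-1-ol | OC/C=C\[C@H](OC)[C@@H](O[Si](C)(C)C(C)(C)C)/C(C)=C\[C@H](C)[C@@H](OC)[C@@H](OC)C[C@H](C)[C@@H](OC)c1cc(OC)cc([N+](=O)[O-])c1OC | intermediate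
37 | (2Z,4S,5S,6Z,8S,9R,10S,12S,13R)-13-(3-amino-2,5-dimethoxyphenyl)-5-(tert-butyldimethylsilyloxy)-4,9,10,13-tetramethoxy-6,8,12-trimethyltrideca-2,6-dien-1-ol | OC/C=C\[C@H](OC)[C@@H](O[Si](C)(C)C(C)(C)C)/C(C)=C\[C@H](C)[C@@H](OC)[C@@H](OC)C[C@H](C)[C@@H](OC)c1cc(OC)cc(N)c1OC | intermediate
38 | diphenyl phosphite | O=[PH](Oc1ccccc1)Oc1ccccc1 | starting material
39 | tert-butyl bromoacetate | BrCC(=O)OC(C)(C)C | starting material
40 | tert-butyl 2-(diphenoxyphosphoryl)acetate | CC(C)(C)OC(=O)CP(=O)(Oc1ccccc1)Oc1ccccc1 | intermediate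
41 | tert-butyl 2-(diphenoxyphosphoryl)propanoate (racemic) | CC(C(=O)OC(C)(C)C)P(=O)(Oc1ccccc1)Oc1ccccc1 | intermediate
42 | 2-(diphenoxyphosphoryl)propanoic acid (racemic) | CC(C(=O)O)P(=O)(Oc1ccccc1)Oc1ccccc1 | intermediate
43 | 2-(diphenoxyphosphoryl)propanamide of aniline 37, amide nitrogen on C20, C3 alcohol free, both epimers at the phosphorus-bearing carbon | OC/C=C\[C@H](OC)[C@@H](O[Si](C)(C)C(C)(C)C)/C(C)=C\[C@H](C)[C@@H](OC)[C@@H](OC)C[C@H](C)[C@@H](OC)c1cc(OC)cc(NC(=O)C(C)P(=O)(Oc2ccccc2)Oc2ccccc2)c1OC | intermediate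
44 | C3 (Z)-enal of phosphonoamide 43, (4Z,8Z), both epimers at the phosphorus-bearing carbon | O=C/C=C\[C@H](OC)[C@@H](O[Si](C)(C)C(C)(C)C)/C(C)=C\[C@H](C)[C@@H](OC)[C@@H](OC)C[C@H](C)[C@@H](OC)c1cc(OC)cc(NC(=O)C(C)P(=O)(Oc2ccccc2)Oc2ccccc2)c1OC | intermediate
45 | (2Z,4Z,8Z)-7-O-(tert-butyldimethylsilyl)-18,21-di-O-methyl macrolactam (6S,7S,10S,11R,12S,14S,15R) | CO[C@H]1[C@@H](OC)C[C@H](C)[C@@H](OC)c2cc(OC)cc(c2OC)NC(=O)/C(C)=C\C=C/[C@H](OC)[C@@H](O[Si](C)(C)C(C)(C)C)/C(C)=C\[C@@H]1C | intermediate
46 | (2Z,4Z,8Z)-7-hydroxy-18,21-di-O-methyl macrolactam (6S,7S,10S,11R,12S,14S,15R) | CO[C@H]1[C@@H](OC)C[C@H](C)[C@@H](OC)c2cc(OC)cc(c2OC)NC(=O)/C(C)=C\C=C/[C@H](OC)[C@@H](O)/C(C)=C\[C@@H]1C | intermediate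
47 | 7-O-(N-trichloroacetylcarbamoyl)-18,21-di-O-methyl macrolactam (formed in the flask) | CO[C@H]1[C@@H](OC)C[C@H](C)[C@@H](OC)c2cc(OC)cc(c2OC)NC(=O)/C(C)=C\C=C/[C@H](OC)[C@@H](OC(=O)NC(=O)C(Cl)(Cl)Cl)/C(C)=C\[C@@H]1C | intermediate
48 | (2Z,4Z,8Z)-7-O-carbamoyl-18,21-di-O-methyl macrolactam (dimethyl ether of the target) | CO[C@H]1[C@@H](OC)C[C@H](C)[C@@H](OC)c2cc(OC)cc(c2OC)NC(=O)/C(C)=C\C=C/[C@H](OC)[C@@H](OC(N)=O)/C(C)=C\[C@@H]1C | intermediate
49 | (2Z,4Z,8Z)-7-O-carbamoyl macrolactam 18,21-quinone | CO[C@H]1[C@@H](OC)C[C@H](C)[C@@H](OC)C2=CC(=O)C=C(C2=O)NC(=O)/C(C)=C\C=C/[C@H](OC)[C@@H](OC(N)=O)/C(C)=C\[C@@H]1C | intermediate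
50 | CNP0109452.1, the (2Z,4Z,8Z)-7-O-carbamoyl macrolactam 18,21-hydroquinone (6S,7S,10S,11R,12S,14S,15R) | CO[C@H]1[C@@H](OC)C[C@H](C)[C@@H](OC)c2cc(O)cc(c2O)NC(=O)/C(C)=C\C=C/[C@H](OC)[C@@H](OC(N)=O)/C(C)=C\[C@@H]1C | target

## Step count and least certain steps

Total step count: 36, of which steps 6, 19 and 27–29 are side branches. Longest linear sequence: 31 steps, from 1 to 50 through steps 1–5, 7–18, 20–26 and 30–36.

**Step 15 (key step).** The most likely failure is catalyst death before ring closure: initiation at the allylically branched vinyl group is slow, the methacrylate is a reluctant partner, and the ester must first rotate out of its preferred conformation. Competing processes are intermolecular cross-metathesis at the vinyl end and hydride-mediated migration of the C9 double bond, which would erode C10. The fallback makes the same lactone by olefination instead of metathesis, setting out from 20 and returning at 23. The C11 hydroxyl of 20 would be silylated (Et3SiCl, imidazole) to the triethylsilyl ether F1. The vinyl group would be cleaved (OsO4 cat., N-methylmorpholine N-oxide; then NaIO4) to the C9 aldehyde F2. A Still–Gennari olefination with ethyl 2-[bis(2,2,2-trifluoroethoxy)phosphoryl]propanoate (KN(SiMe3)2, 18-crown-6, −78 °C) would give the Z-enoate F3. HF·pyridine would then remove the silyl group, and the freed C11 hydroxyl, held cis to the ester, should lactonize to 23.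

**Step 32.** Three processes threaten this step: erosion of Z selectivity at C2=C3, because ring strain in the cyclizing transition states can override the reagent's kinetic preference; base-induced isomerization of the Z-enal before it reacts; and oligomerization. The fallback separates olefination from ring closure, setting out from 36 and returning at 45. 36 would be oxidized (MnO2) to the nitro Z-enal F4. F4 would be olefinated intermolecularly with ethyl 2-(diphenoxyphosphoryl)propanoate (NaI, DBU) to the (2Z,4Z)-dienoate F5, where the isomers can be separated. The nitro group would be reduced (Fe, NH4Cl) to the anilino ester F6, and the ester hydrolysed (LiOH, THF/MeOH/H2O) to the amino acid F7. F7 would be closed by macrolactamization under high dilution (bis(2-oxo-3-oxazolidinyl)phosphinic chloride, i-Pr2NEt, toluene) to 45.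

**Step 16.** The hydroxy amide may close back to the lactone on work-up or during the methylation of step 17, since the Z alkene holds the C11 hydroxyl next to C7. The hindered α-methyl lactone may also react slowly, giving time for conjugate addition of the aluminium amide. The fallback opens the ring by reduction, setting out from 23 and returning at 26. Excess i-Bu2AlH (CH2Cl2, −78 → 0 °C) would give the Z-diol F8. The primary allylic hydroxyl would be silylated selectively (t-BuMe2SiCl, imidazole) to F9, and the C11 hydroxyl methylated (Me3OBF4, 1,8-bis(dimethylamino)naphthalene) to F10. HF·pyridine would free the allylic alcohol F11, and MnO2 would oxidize it to 26.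

**Step 20.** The α-methyl Z-enal may isomerize to the E-enal under the amine and boron Lewis acid, a process favoured by relief of strain between the formyl group and C10. The hindered aldehyde may also add slowly, so the isomerization gains ground. The fallback sets C6 and C7 by allylboration under base-free conditions, setting out from 26 and returning at 33. Brown γ-alkoxyallylboration with the (Z)-γ-methoxyallylborane from allyl methyl ether (s-BuLi; (+)-Ipc2BOMe; BF3·OEt2; −78 °C) would give the syn methoxy alcohol F12. Silylation (t-BuMe2SiOTf, 2,6-lutidine) would give F13. Selective Johnson–Lemieux cleavage of the monosubstituted alkene (OsO4 cat., N-methylmorpholine N-oxide; NaIO4), which is far more accessible than the hindered trisubstituted C8=C9 bond, would give 33.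

**Step 8.** Diimide reacts sluggishly with an electron-poor 1,2-disubstituted alkene and disproportionates in competition, so the reduction may stop short and leave inseparable alkene. The fallback builds the saturated chain by alkylation, setting out from 6 and returning at 13. 6 would be converted (Tf2O, 2,6-lutidine, −78 °C) to the triflate F14, and this alkylated with the lithium enolate of tert-butyl acetate (LiN(i-Pr)2, THF, −78 °C) to the tert-butyl ester F15. CF3CO2H would give the acid F16. Activation with t-BuCOCl/Et3N and addition of lithiated 9 would give 13.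

## Further compounds

F1 | step 15 | triethylsilyl ether of 20 | C=C[C@H](C)[C@@H](O[Si](CC)(CC)CC)[C@@H](OC)C[C@H](C)[C@@H](OC)c1cc(OC)cc([N+](=O)[O-])c1OC
F2 | step 15 | C9 aldehyde with C11 triethylsilyl ether | O=C[C@H](C)[C@@H](O[Si](CC)(CC)CC)[C@@H](OC)C[C@H](C)[C@@H](OC)c1cc(OC)cc([N+](=O)[O-])c1OC
F3 | step 15 | ethyl (Z)-2-methyl-2-enoate with C11 triethylsilyl ether | CCOC(=O)/C(C)=C\[C@H](C)[C@@H](O[Si](CC)(CC)CC)[C@@H](OC)C[C@H](C)[C@@H](OC)c1cc(OC)cc([N+](=O)[O-])c1OC
F4 | step 32 | nitro (2Z,6Z)-dienal from 36 | O=C/C=C\[C@H](OC)[C@@H](O[Si](C)(C)C(C)(C)C)/C(C)=C\[C@H](C)[C@@H](OC)[C@@H](OC)C[C@H](C)[C@@H](OC)c1cc(OC)cc([N+](=O)[O-])c1OC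
F5 | step 32 | ethyl (2Z,4Z,8Z)-trienoate, nitro arene | CCOC(=O)/C(C)=C\C=C/[C@H](OC)[C@@H](O[Si](C)(C)C(C)(C)C)/C(C)=C\[C@H](C)[C@@H](OC)[C@@H](OC)C[C@H](C)[C@@H](OC)c1cc(OC)cc([N+](=O)[O-])c1OC
F6 | step 32 | ethyl (2Z,4Z,8Z)-trienoate, amino arene | CCOC(=O)/C(C)=C\C=C/[C@H](OC)[C@@H](O[Si](C)(C)C(C)(C)C)/C(C)=C\[C@H](C)[C@@H](OC)[C@@H](OC)C[C@H](C)[C@@H](OC)c1cc(OC)cc(N)c1OC
F7 | step 32 | (2Z,4Z,8Z)-amino acid (seco acid) | OC(=O)/C(C)=C\C=C/[C@H](OC)[C@@H](O[Si](C)(C)C(C)(C)C)/C(C)=C\[C@H](C)[C@@H](OC)[C@@H](OC)C[C@H](C)[C@@H](OC)c1cc(OC)cc(N)c1OC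
F8 | step 16 | (Z)-C7,C11-diol from reduction of 23 | OC/C(C)=C\[C@H](C)[C@@H](O)[C@@H](OC)C[C@H](C)[C@@H](OC)c1cc(OC)cc([N+](=O)[O-])c1OC
F9 | step 16 | C7 tert-butyldimethylsilyl ether of the diol | CC(C)(C)[Si](C)(C)OC/C(C)=C\[C@H](C)[C@@H](O)[C@@H](OC)C[C@H](C)[C@@H](OC)c1cc(OC)cc([N+](=O)[O-])c1OC
F10 | step 16 | C11 methyl ether with C7 silyl ether | CC(C)(C)[Si](C)(C)OC/C(C)=C\[C@H](C)[C@@H](OC)[C@@H](OC)C[C@H](C)[C@@H](OC)c1cc(OC)cc([N+](=O)[O-])c1OC
F11 | step 16 | (Z)-allylic alcohol with C11 methyl ether | OC/C(C)=C\[C@H](C)[C@@H](OC)[C@@H](OC)C[C@H](C)[C@@H](OC)c1cc(OC)cc([N+](=O)[O-])c1OC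
F12 | step 20 | syn C6-methoxy C7-hydroxy terminal alkene | C=C[C@H](OC)[C@@H](O)/C(C)=C\[C@H](C)[C@@H](OC)[C@@H](OC)C[C@H](C)[C@@H](OC)c1cc(OC)cc([N+](=O)[O-])c1OC
F13 | step 20 | C7 tert-butyldimethylsilyl ether of the terminal alkene | C=C[C@H](OC)[C@@H](O[Si](C)(C)C(C)(C)C)/C(C)=C\[C@H](C)[C@@H](OC)[C@@H](OC)C[C@H](C)[C@@H](OC)c1cc(OC)cc([N+](=O)[O-])c1OC
F14 | step 8 | trifluoromethanesulfonate of 6 | FC(F)(F)S(=O)(=O)OC[C@H](C)[C@@H](OC)c1cc(OC)cc([N+](=O)[O-])c1OC
F15 | step 8 | tert-butyl (4S,5R)-5-(2,5-dimethoxy-3-nitrophenyl)-5-methoxy-4-methylpentanoate | CC(C)(C)OC(=O)CC[C@H](C)[C@@H](OC)c1cc(OC)cc([N+](=O)[O-])c1OC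
F16 | step 8 | (4S,5R)-5-(2,5-dimethoxy-3-nitrophenyl)-5-methoxy-4-methylpentanoic acid | OC(=O)CC[C@H](C)[C@@H](OC)c1cc(OC)cc([N+](=O)[O-])c1OC
A1 | alternative 1 | N-(4-methoxybenzyl) macrolactam with C21 phenol and C18 methyl ether | CO[C@H]1[C@@H](OC)C[C@H](C)[C@@H](OC)c2cc(OC)cc(c2O)N(Cc3ccc(OC)cc3)C(=O)/C(C)=C\C=C/[C@H](OC)[C@@H](OC(N)=O)/C(C)=C\[C@@H]1C
A2 | alternative 2 | macrocyclic 4,5-didehydro enyne lactam, silyl protected | CO[C@H]1[C@@H](OC)C[C@H](C)[C@@H](OC)c2cc(O[Si](C(C)C)(C(C)C)C(C)C)cc(c2O[Si](C(C)C)(C(C)C)C(C)C)NC(=O)/C(C)=C\C#C[C@H](OC)[C@@H](O[Si](CC)(CC)CC)/C(C)=C\[C@@H]1C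
A3 | alternative 2 | molybdenum alkylidyne Mo(≡CC6H4OMe)(OSiPh3)3 | COc1ccc(cc1)C#[Mo](O[Si](c1ccccc1)(c1ccccc1)c1ccccc1)(O[Si](c1ccccc1)(c1ccccc1)c1ccccc1)O[Si](c1ccccc1)(c1ccccc1)c1ccccc1
A4 | alternative 3 | macrolactam with allyl-protected phenols and C7 silyl ether | CO[C@H]1[C@@H](OC)C[C@H](C)[C@@H](OC)c2cc(OCC=C)cc(c2OCC=C)NC(=O)/C(C)=C\C=C/[C@H](OC)[C@@H](O[Si](C)(C)C(C)(C)C)/C(C)=C\[C@@H]1C
A5 | alternative 3 | copper monoiodide CuI | [Cu+].[I-]
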